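**Plan**

- Retrosynthesis: ring C is opened at O1–C2 and C2–C3 (C2 becomes a one-carbon unit), then C4–C4a is cut, giving a ring A aryl metal and a ring B arylacetaldehyde.
- Ring B is cut at C3'–C4', C1'–C2' and C4'–C5'. Its chain at C3' between the oxygens on C2' and C4', with OMe on C5' and a carbon arm on C1', maps onto a siloxyalkyne (C2', C3') and a (2-methoxyvinyl)ketene (C4', C1', C6', C5').
- Forward: diazo enone 8 and siloxyalkyne 14 are made separately; ring B arises first by benzannulation, ring A is joined through C4–C4a, and ring C is closed last.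
- Stereochemistry: the target has no stereocentre; the transient centres in 16, 18 and 26 are erased within the route.
- Acid is avoided after ring B exists, because the tertiary alcohol would close onto an ortho phenol to a chroman; both silyl ethers leave with fluoride at the end.

Key step: step 7

Remark: ring B is numbered with primes (C1' is bonded to C3 of the chromenone); compounds 1, 2, 9 and 22 are taken as purchasable.

**Route**

Step 1
Reactants: 1 methyl 4-chloro-4-oxobutanoate; 2 ethynyltrimethylsilane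
Product: 3 methyl 4-oxo-6-(trimethylsilyl)hex-5-ynoate
Conditions: PdCl2(PPh3)2 (cat.), CuI (cat.), Et3N, THF, rt
Reagents that add atoms: none
Why: Acyl Sonogashira coupling, in which the copper acetylide of 2 is acylated through the acyl–palladium species from 1; the methyl ester and the C–Si bond should survive these mild conditions.

Step 2
Reactants: 3 methyl 4-oxo-6-(trimethylsilyl)hex-5-ynoate
Product: 5 methyl (E)-6-methoxy-4-oxohex-5-enoate, via methyl 4-oxohex-5-ynoate 4 (not isolated)
Conditions: K2CO3 (0.2 equiv), MeOH, 0 °C to rt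
Reagents that add atoms: methanol, CO
Why: Methoxide cleaves the alkynyl–silicon bond and then adds to terminal ynone 4 (oxa-Michael addition); the reversible addition should settle on the E enol ether, and the reaction is stopped before a second methanol adds.

Step 3
Reactants: 5 methyl (E)-6-methoxy-4-oxohex-5-enoate
Product: 8 methyl (E)-3-diazo-6-methoxy-4-oxohex-5-enoate, via lithium enolate 6 (not isolated), via trifluoroacetyl ketone 7 (not isolated)
Conditions: LiN(SiMe3)2, THF, −78 °C; CF3CO2CH2CF3; then MsN3, Et3N, H2O, MeCN, rt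
Reagents that add atoms: methanesulfonyl azide, CS(=O)(=O)N=[N+]=[N-]; 2,2,2-trifluoroethyl trifluoroacetate, O=C(OCC(F)(F)F)C(F)(F)F (trifluoroacetyl group of 7 only); LiN(SiMe3)2, [Li]N([Si](C)(C)C)[Si](C)(C)C (lithium of 6 only)
Why: Detrifluoroacetylative diazo transfer: the hindered amide base enolises the ketone (more acidic than the ester, and no conjugate addition to the vinylogous ester), Claisen trifluoroacetylation activates C3, and the sulfonyl azide transfers N2 with loss of the trifluoroacetyl group.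

Step 4
Reactants: 9 methyl pent-4-ynoate
Product: 10 2-methylhex-5-yn-2-ol
Conditions: MeMgBr (3.3 equiv), THF, 0 °C to rt; aq NH4Cl
Reagents that add atoms: methylmagnesium bromide, C[Mg]Br
Why: Double Grignard addition to the ester gives the tertiary alcohol; the third equivalent is consumed by the acetylenic hydrogen, which returns on work-up.

Step 5
Reactants: 10 2-methylhex-5-yn-2-ol
Product: 11 triethyl[(2-methylhex-5-yn-2-yl)oxy]silane
Conditions: Et3SiOTf, 2,6-lutidine, CH2Cl2, 0 °C
Reagents that add atoms: triethylsilyl trifluoromethanesulfonate, CC[Si](CC)(CC)OS(=O)(=O)C(F)(F)F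
Why: Silyl triflate with a hindered pyridine base is the standard silylation of a tertiary alcohol; the resulting ether withstands the bases used later and leaves with fluoride at the end.

Step 6
Reactants: 11 triethyl[(2-methylhex-5-yn-2-yl)oxy]silane
Product: 14 triisopropyl[(5-methyl-5-triethylsilyloxyhex-1-yn-1-yl)oxy]silane, via lithium acetylide 12 (not isolated), via lithium ynolate 13 (not isolated)
Conditions: n-BuLi, THF, −78 °C; LiOOt-Bu (from t-BuOOH and LiN(SiMe3)2), −78 to 0 °C; i-Pr3SiOTf, −78 to 0 °C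
Reagents that add atoms: tert-butyl hydroperoxide, CC(C)(C)OO (ynolate oxygen); triisopropylsilyl trifluoromethanesulfonate, CC(C)[Si](OS(=O)(=O)C(F)(F)F)(C(C)C)C(C)C; n-BuLi, [Li]CCCC (lithium of 12 and 13 only)
Why: Oxidation of the lithium acetylide by lithium tert-butyl peroxide (Julia ynolate synthesis) gives ynolate 13, which the bulky silyl triflate should trap on oxygen to give the siloxyalkyne.

Step 7
Reactants: 8 methyl (E)-3-diazo-6-methoxy-4-oxohex-5-enoate; 14 triisopropyl[(5-methyl-5-triethylsilyloxyhex-1-yn-1-yl)oxy]silane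
Product: 19 methyl 2-[4-hydroxy-5-methoxy-3-(3-methyl-3-triethylsilyloxybutyl)-2-(triisopropylsilyloxy)phenyl]acetate, via vinylketene 15 (not isolated), via cyclobutenone 16 (not isolated), via dienylketene 17 (not isolated), via cyclohexadienone 18 (not isolated)
Conditions: 8 (1.3 equiv), hν (254 nm, quartz), ClCH2CH2Cl, rt; then 80 °C
Reagents that add atoms: none
Why: Irradiation expels N2 from 8 with 1,2-shift of the 2-methoxyvinyl group (photochemical Wolff rearrangement) to give vinylketene 15, whose electrophilic ketene carbon is attacked by the electron-rich, chain-bearing carbon of siloxyalkyne 14 in a [2+2] cycloaddition to cyclobutenone 16. Heating opens 16 by 4π electrocyclic cleavage to dienylketene 17; ring B then closes by 6π electrocyclisation of the ketene carbon onto the methoxy-bearing vinyl terminus to give dienone 18, which tautomerises to phenol 19. This is the photochemical diazo ketone variant of the Danheiser benzannulation with siloxyalkynes. The new bonds are C3'–C4' and C1'–C2' (cycloaddition) and C4'–C5' (6π closure); no stereocentre remains, since those of 16 and 18 are transient. The step needs Wolff shift to outrun 1,2-hydrogen shift from the CH2CO2Me group, which photolysis of the diazo ketone and the electron-poor character of those hydrogens should favour. It also needs head-to-tail [2+2] regiochemistry, which is fixed by the polarity of the ynol ether against the ketene carbonyl carbon and places the chain at C3' between the C4' hydroxyl and the C2' silyl ether.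

Step 8
Reactants: 19 methyl 2-[4-hydroxy-5-methoxy-3-(3-methyl-3-triethylsilyloxybutyl)-2-(triisopropylsilyloxy)phenyl]acetate
Product: 20 methyl 2-[4-(benzyloxy)-5-methoxy-3-(3-methyl-3-triethylsilyloxybutyl)-2-(triisopropylsilyloxy)phenyl]acetate
Conditions: BnBr, K2CO3, DMF, rt
Reagents that add atoms: benzyl bromide, BrCc1ccccc1
Why: Williamson etherification of the only free phenol; carbonate should not touch the ester α-position or the silyl ethers, and the benzyl group shields the guaiacol-type phenol from the later oxidant.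

Step 9
Reactants: 20 methyl 2-[4-(benzyloxy)-5-methoxy-3-(3-methyl-3-triethylsilyloxybutyl)-2-(triisopropylsilyloxy)phenyl]acetate
Product: 21 2-[4-(benzyloxy)-5-methoxy-3-(3-methyl-3-triethylsilyloxybutyl)-2-(triisopropylsilyloxy)phenyl]acetaldehyde
Conditions: i-Bu2AlH (1.1 equiv), CH2Cl2, −78 °C; MeOH, aq potassium sodium tartrate
Reagents that add atoms: none
Why: Partial ester reduction: hydride delivery at low temperature stops at the aluminium hemiacetal, which releases the arylacetaldehyde only on work-up.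

Step 10
Reactants: 22 1,3,5-tris(benzyloxy)benzene
Product: 23 2-bromo-1,3,5-tris(benzyloxy)benzene
Conditions: NBS, CH2Cl2, −78 to 0 °C
Reagents that add atoms: N-bromosuccinimide, O=C1CCC(=O)N1Br
Why: Electrophilic aromatic bromination of the phloroglucinol triether should occur once, at one of three equivalent positions between two ether oxygens.

Step 11
Reactants: 23 2-bromo-1,3,5-tris(benzyloxy)benzene; 21 2-[4-(benzyloxy)-5-methoxy-3-(3-methyl-3-triethylsilyloxybutyl)-2-(triisopropylsilyloxy)phenyl]acetaldehyde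
Product: 26 2-[4-(benzyloxy)-5-methoxy-3-(3-methyl-3-triethylsilyloxybutyl)-2-(triisopropylsilyloxy)phenyl]-1-[2,4,6-tris(benzyloxy)phenyl]ethan-1-ol (racemic), via aryllithium 24 (not isolated), via arylcerium dichloride 25 (not isolated)
Conditions: 23, n-BuLi, THF, −78 °C; CeCl3, −78 °C; then 21, −78 °C; aq NH4Cl at −78 °C
Reagents that add atoms: n-BuLi, [Li]CCCC (lithium of 24 only); CeCl3, Cl[Ce](Cl)Cl (cerium and chlorine of 25 only)
Why: Bromine–lithium exchange and transmetalation to the less basic organocerium reagent should give clean 1,2-addition to the enolisable aldehyde (Imamoto organocerium addition); the cold quench prevents silyl transfer from the C2' oxygen to the new alkoxide, and the racemic carbinol centre is destroyed in step 12.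

Step 12
Reactants: 26 2-[4-(benzyloxy)-5-methoxy-3-(3-methyl-3-triethylsilyloxybutyl)-2-(triisopropylsilyloxy)phenyl]-1-[2,4,6-tris(benzyloxy)phenyl]ethan-1-ol
Product: 27 2-[4-(benzyloxy)-5-methoxy-3-(3-methyl-3-triethylsilyloxybutyl)-2-(triisopropylsilyloxy)phenyl]-1-[2,4,6-tris(benzyloxy)phenyl]ethan-1-one
Conditions: Dess–Martin periodinane, pyridine, CH2Cl2, 0 °C to rt
Reagents that add atoms: none
Why: Dess–Martin oxidation under buffered, non-acidic conditions should convert the electron-rich benzylic alcohol to the deoxybenzoin without dehydration to a stilbene.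

Step 13
Reactants: 27 2-[4-(benzyloxy)-5-methoxy-3-(3-methyl-3-triethylsilyloxybutyl)-2-(triisopropylsilyloxy)phenyl]-1-[2,4,6-tris(benzyloxy)phenyl]ethan-1-one
Product: 28 2-[4-hydroxy-5-methoxy-3-(3-methyl-3-triethylsilyloxybutyl)-2-(triisopropylsilyloxy)phenyl]-1-(2,4,6-trihydroxyphenyl)ethan-1-one
Conditions: H2 (1 atm), Pd/C, EtOAc, rt
Reagents that add atoms: none
Why: Hydrogenolysis removes all four benzyl ethers, while the silyl ethers and the deactivated aryl ketone should persist in an aprotic solvent; the C2' silyl ether is kept so that the ketone cannot close to a benzofuran.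

Step 14
Reactants: 28 2-[4-hydroxy-5-methoxy-3-(3-methyl-3-triethylsilyloxybutyl)-2-(triisopropylsilyloxy)phenyl]-1-(2,4,6-trihydroxyphenyl)ethan-1-one
Product: 30 5,7-dihydroxy-3-[4-hydroxy-5-methoxy-3-(3-methyl-3-triethylsilyloxybutyl)-2-(triisopropylsilyloxy)phenyl]-4H-chromen-4-one, via enaminone 29 (not isolated)
Conditions: Me2NCH(OMe)2, THF, 60 °C
Reagents that add atoms: N,N-dimethylformamide dimethyl acetal, COC(OC)N(C)C
Why: Classical isoflavone synthesis from a 2-hydroxydeoxybenzoin: the amide acetal condenses at the activated methylene to enaminone 29, and an ortho hydroxyl of ring A (both are equivalent) displaces dimethylamine to close ring C by addition–elimination.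

Step 15
Reactants: 30 5,7-dihydroxy-3-[4-hydroxy-5-methoxy-3-(3-methyl-3-triethylsilyloxybutyl)-2-(triisopropylsilyloxy)phenyl]-4H-chromen-4-one
Product: 31 5,7-dihydroxy-3-[2,4-dihydroxy-3-(3-hydroxy-3-methylbutyl)-5-methoxyphenyl]-4H-chromen-4-one
Conditions: n-Bu4NF, AcOH, THF, 0 °C to rt
Reagents that add atoms: none
Why: Fluoride cleaves the aryl triisopropylsilyl ether and the tertiary triethylsilyl ether; the acetic acid buffer protects the base-sensitive pyranone, and the absence of strong acid prevents chroman formation from the tertiary alcohol.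

**Compound list**

1 | methyl 4-chloro-4-oxobutanoate | COC(=O)CCC(Cl)=O | starting material
2 | ethynyltrimethylsilane | C#C[Si](C)(C)C | starting material
3 | methyl 4-oxo-6-(trimethylsilyl)hex-5-ynoate | COC(=O)CCC(=O)C#C[Si](C)(C)C | intermediate
4 | methyl 4-oxohex-5-ynoate | COC(=O)CCC(=O)C#C | intermediate
5 | methyl (E)-6-methoxy-4-oxohex-5-enoate | COC(=O)CCC(=O)/C=C/OC | intermediate
6 | lithium enolate of 5 across C3–C4 (enolate geometry immaterial) | [Li+].[O-]C(=CCC(=O)OC)/C=C/OC | intermediate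
7 | methyl (E)-6-methoxy-4-oxo-3-(2,2,2-trifluoroacetyl)hex-5-enoate (racemic, enolisable) | COC(=O)CC(C(=O)C(F)(F)F)C(=O)/C=C/OC | intermediate
8 | methyl (E)-3-diazo-6-methoxy-4-oxohex-5-enoate | COC(=O)CC(=[N+]=[N-])C(=O)/C=C/OC | intermediate
9 | methyl pent-4-ynoate | COC(=O)CCC#C | starting material
10 | 2-methylhex-5-yn-2-ol | CC(C)(O)CCC#C | intermediate
11 | triethyl[(2-methylhex-5-yn-2-yl)oxy]silane | CC[Si](CC)(CC)OC(C)(C)CCC#C | intermediate
12 | [5-methyl-5-(triethylsilyloxy)hex-1-yn-1-yl]lithium | [Li]C#CCCC(C)(C)O[Si](CC)(CC)CC | intermediate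
13 | lithium 5-methyl-5-(triethylsilyloxy)hex-1-yn-1-olate | [Li+].[O-]C#CCCC(C)(C)O[Si](CC)(CC)CC | intermediate
14 | triisopropyl[(5-methyl-5-triethylsilyloxyhex-1-yn-1-yl)oxy]silane | CC(C)[Si](OC#CCCC(C)(C)O[Si](CC)(CC)CC)(C(C)C)C(C)C | intermediate
15 | methyl (E)-5-methoxy-3-(oxomethylidene)pent-4-enoate | COC(=O)CC(=C=O)/C=C/OC | intermediate
16 | methyl 2-[1-[(E)-2-methoxyethenyl]-3-(3-methyl-3-triethylsilyloxybutyl)-4-oxo-2-(triisopropylsilyloxy)cyclobut-2-en-1-yl]acetate (racemic) | COC(=O)CC1(/C=C/OC)C(=O)C(CCC(C)(C)O[Si](CC)(CC)CC)=C1O[Si](C(C)C)(C(C)C)C(C)C | intermediate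
17 | dienylketene O=C=C(R)–C(OSi-i-Pr3)=C(CH2CO2Me)–CH=CH–OMe, R = 3-methyl-3-triethylsilyloxybutyl, ketene and (E)-methoxyvinyl groups cis | O=C=C(CCC(C)(C)O[Si](CC)(CC)CC)/C(O[Si](C(C)C)(C(C)C)C(C)C)=C(/CC(=O)OC)\C=C\OC | intermediate
18 | methyl 2-[3-methoxy-4-oxo-5-(3-methyl-3-triethylsilyloxybutyl)-6-(triisopropylsilyloxy)cyclohexa-1,5-dien-1-yl]acetate (racemic) | COC(=O)CC1=CC(OC)C(=O)C(CCC(C)(C)O[Si](CC)(CC)CC)=C1O[Si](C(C)C)(C(C)C)C(C)C | intermediate
19 | methyl 2-[4-hydroxy-5-methoxy-3-(3-methyl-3-triethylsilyloxybutyl)-2-(triisopropylsilyloxy)phenyl]acetate | COC(=O)Cc1cc(OC)c(O)c(CCC(C)(C)O[Si](CC)(CC)CC)c1O[Si](C(C)C)(C(C)C)C(C)C | intermediate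
20 | methyl 2-[4-(benzyloxy)-5-methoxy-3-(3-methyl-3-triethylsilyloxybutyl)-2-(triisopropylsilyloxy)phenyl]acetate | COC(=O)Cc1cc(OC)c(OCc2ccccc2)c(CCC(C)(C)O[Si](CC)(CC)CC)c1O[Si](C(C)C)(C(C)C)C(C)C | intermediate
21 | 2-[4-(benzyloxy)-5-methoxy-3-(3-methyl-3-triethylsilyloxybutyl)-2-(triisopropylsilyloxy)phenyl]acetaldehyde | O=CCc1cc(OC)c(OCc2ccccc2)c(CCC(C)(C)O[Si](CC)(CC)CC)c1O[Si](C(C)C)(C(C)C)C(C)C | intermediate
22 | 1,3,5-tris(benzyloxy)benzene | C(Oc1cc(OCc2ccccc2)cc(OCc2ccccc2)c1)c1ccccc1 | starting material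
23 | 2-bromo-1,3,5-tris(benzyloxy)benzene | Brc1c(OCc2ccccc2)cc(OCc2ccccc2)cc1OCc1ccccc1 | intermediate
24 | [2,4,6-tris(benzyloxy)phenyl]lithium | [Li]c1c(OCc2ccccc2)cc(OCc2ccccc2)cc1OCc1ccccc1 | intermediate
25 | dichloro[2,4,6-tris(benzyloxy)phenyl]cerium | Cl[Ce](Cl)c1c(OCc2ccccc2)cc(OCc2ccccc2)cc1OCc1ccccc1 | intermediate
26 | 2-[4-(benzyloxy)-5-methoxy-3-(3-methyl-3-triethylsilyloxybutyl)-2-(triisopropylsilyloxy)phenyl]-1-[2,4,6-tris(benzyloxy)phenyl]ethan-1-ol (racemic) | OC(Cc1cc(OC)c(OCc2ccccc2)c(CCC(C)(C)O[Si](CC)(CC)CC)c1O[Si](C(C)C)(C(C)C)C(C)C)c1c(OCc2ccccc2)cc(OCc2ccccc2)cc1OCc1ccccc1 | intermediate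
27 | 2-[4-(benzyloxy)-5-methoxy-3-(3-methyl-3-triethylsilyloxybutyl)-2-(triisopropylsilyloxy)phenyl]-1-[2,4,6-tris(benzyloxy)phenyl]ethan-1-one | O=C(Cc1cc(OC)c(OCc2ccccc2)c(CCC(C)(C)O[Si](CC)(CC)CC)c1O[Si](C(C)C)(C(C)C)C(C)C)c1c(OCc2ccccc2)cc(OCc2ccccc2)cc1OCc1ccccc1 | intermediate
28 | 2-[4-hydroxy-5-methoxy-3-(3-methyl-3-triethylsilyloxybutyl)-2-(triisopropylsilyloxy)phenyl]-1-(2,4,6-trihydroxyphenyl)ethan-1-one | O=C(Cc1cc(OC)c(O)c(CCC(C)(C)O[Si](CC)(CC)CC)c1O[Si](C(C)C)(C(C)C)C(C)C)c1c(O)cc(O)cc1O | intermediate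
29 | 3-(dimethylamino)-2-[4-hydroxy-5-methoxy-3-(3-methyl-3-triethylsilyloxybutyl)-2-(triisopropylsilyloxy)phenyl]-1-(2,4,6-trihydroxyphenyl)prop-2-en-1-one (alkene geometry immaterial) | CN(C)C=C(C(=O)c1c(O)cc(O)cc1O)c1cc(OC)c(O)c(CCC(C)(C)O[Si](CC)(CC)CC)c1O[Si](C(C)C)(C(C)C)C(C)C | intermediate
30 | 5,7-dihydroxy-3-[4-hydroxy-5-methoxy-3-(3-methyl-3-triethylsilyloxybutyl)-2-(triisopropylsilyloxy)phenyl]-4H-chromen-4-one | COc1cc(-c2coc3cc(O)cc(O)c3c2=O)c(O[Si](C(C)C)(C(C)C)C(C)C)c(CCC(C)(C)O[Si](CC)(CC)CC)c1O | intermediate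
31 | 5,7-dihydroxy-3-[2,4-dihydroxy-3-(3-hydroxy-3-methylbutyl)-5-methoxyphenyl]-4H-chromen-4-one | COc1cc(-c2coc3cc(O)cc(O)c3c2=O)c(O)c(CCC(C)(C)O)c1O | target

**Step count and risks**

Total step count: 15. Longest linear sequence: 11 steps (steps 1, 2, 3, 7, 8, 9, 11, 12, 13, 14, 15; the branch through steps 4, 5, 6 is equally long).

Steps most likely to fail:

1. Step 7. A 1,2-hydrogen shift from the CH2CO2Me group to the carbene carbon, or secondary photolysis of the products, may outrun the Wolff rearrangement and cycloaddition. The fallback uses a diazo ketone with no hydrogen next to the diazo carbon and adds the acetate arm afterwards. It sets out from 14 and commercial (E)-4-methoxybut-3-en-2-one. Diazo transfer as in step 3 should give (E)-1-diazo-4-methoxybut-3-en-2-one F1. Photolysis of F1 with 14 and heating, as in step 7, should give 2-methoxy-6-(3-methyl-3-triethylsilyloxybutyl)-5-(triisopropylsilyloxy)phenol F2. NBS should brominate para to the free hydroxyl to give 4-bromo-6-methoxy-2-(3-methyl-3-triethylsilyloxybutyl)-3-(triisopropylsilyloxy)phenol F3. Benzylation (BnBr, K2CO3, DMF) then gives [3-(benzyloxy)-6-bromo-4-methoxy-2-(3-methyl-3-triethylsilyloxybutyl)phenoxy]triisopropylsilane F4. Palladium-catalysed coupling of F4 with the Reformatsky reagent BrZnCH2CO2Me (Pd(dba)2, P(t-Bu)3, THF) installs the arm and returns to the route at 20.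

2. Step 3. Deprotonation at the ester α-carbon may compete with enolisation of the ketone, or the base may degrade the enol ether, so that trifluoroacetylation occurs at the wrong site. The fallback replaces hard enolisation by soft enolisation, to which the ester does not respond. It sets out from 5. Me3SiOTf and Et3N (CH2Cl2, 0 °C) should silylate only the ketone, giving methyl (5E)-6-methoxy-4-(trimethylsilyloxy)hexa-3,5-dienoate F5. Trifluoroacetic anhydride then acylates the nucleophilic C3 of this siloxydiene (Mukaiyama-type acylation), which returns to the route at 7. MsN3 and Et3N complete the transfer to 8.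

3. Step 14. The amide acetal may methylate the free phenols, or condensation at the methylene flanked by two ortho-substituted rings may be slow. The fallback installs the one-carbon unit before the phenols are unveiled. It sets out from 27. Heating 27 in neat Me2NCH(OMe)2 at 90 °C should give 2-[4-(benzyloxy)-5-methoxy-3-(3-methyl-3-triethylsilyloxybutyl)-2-(triisopropylsilyloxy)phenyl]-3-(dimethylamino)-1-[2,4,6-tris(benzyloxy)phenyl]prop-2-en-1-one F6. Hydrogenolysis (H2, Pd/C, EtOAc) then removes the benzyl groups, and the freed ortho hydroxyl should close ring C with loss of dimethylamine, returning to the route at 30.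

**Further compounds**

F1 | step 7 | (E)-1-diazo-4-methoxybut-3-en-2-one | CO/C=C/C(=O)C=[N+]=[N-]
F2 | step 7 | 2-methoxy-6-(3-methyl-3-triethylsilyloxybutyl)-5-(triisopropylsilyloxy)phenol | COc1ccc(O[Si](C(C)C)(C(C)C)C(C)C)c(CCC(C)(C)O[Si](CC)(CC)CC)c1O
F3 | step 7 | 4-bromo-6-methoxy-2-(3-methyl-3-triethylsilyloxybutyl)-3-(triisopropylsilyloxy)phenol | COc1cc(Br)c(O[Si](C(C)C)(C(C)C)C(C)C)c(CCC(C)(C)O[Si](CC)(CC)CC)c1O
F4 | step 7 | [3-(benzyloxy)-6-bromo-4-methoxy-2-(3-methyl-3-triethylsilyloxybutyl)phenoxy]triisopropylsilane | COc1cc(Br)c(O[Si](C(C)C)(C(C)C)C(C)C)c(CCC(C)(C)O[Si](CC)(CC)CC)c1OCc1ccccc1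
F5 | step 3 | methyl (5E)-6-methoxy-4-(trimethylsilyloxy)hexa-3,5-dienoate | COC(=O)CC=C(O[Si](C)(C)C)/C=C/OC
F6 | step 14 | 2-[4-(benzyloxy)-5-methoxy-3-(3-methyl-3-triethylsilyloxybutyl)-2-(triisopropylsilyloxy)phenyl]-3-(dimethylamino)-1-[2,4,6-tris(benzyloxy)phenyl]prop-2-en-1-one | CN(C)C=C(C(=O)c1c(OCc2ccccc2)cc(OCc2ccccc2)cc1OCc1ccccc1)c1cc(OC)c(OCc2ccccc2)c(CCC(C)(C)O[Si](CC)(CC)CC)c1O[Si](C(C)C)(C(C)C)C(C)C
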